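Everything rests on opening ring B of the isocoumarin at C4–C4a, C1–C8a and C1–O2. The feature exploited is that the two anchor atoms of ring B, C4a and C8a, are neighbouring carbons of ring A, with the C8 oxygen flanking C8a, which is exactly the substitution pattern left when 3,5-dimethoxybenzyne is trapped. In one operation a trifluoromethyl 1,3-diketone is C-arylated at its methylene carbon, its trifluoroacetyl group shifts to the adjacent aryl carbon and the ketone enolate oxygen closes the pyranone with loss of fluoroform. The diketone already holds the complete lactone, both stereocentres and the CHCl2 group, as the 3'-O-benzyl ether, and is made from (R)-malic acid.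

Key step: step 12

Remark 1: in the (3'S,5'R) target the 3'-oxygen is cis to CHCl2 on the lactone, whereas chelate-controlled allylation of a dichloromethyl ketone should put the new CH2 arm cis to that oxygen; the side chain is therefore built in the (R)-malic acid series and C3' is inverted once (step 8).
Remark 2: lithiated, titanium-bound and other ionic states of a numbered compound are treated as reactive states of that compound and are not numbered separately.

Step 1
Reactants: 1 3,5-dimethoxyphenol
Product: 2 3,5-dimethoxyphenyl N-isopropylcarbamate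
Conditions: iPrNCO, Et3N (cat.), CH2Cl2, rt
Reagents that add atoms: isopropyl isocyanate, CC(C)N=C=O
Why: Amine-catalysed addition of the phenol to the isocyanate (carbamoylation) should give the N–H carbamate, a strong ortho-directing group that can later be removed under mild conditions.

Step 2
Reactants: 2 3,5-dimethoxyphenyl N-isopropylcarbamate
Product: 5 3,5-dimethoxy-2-(trimethylsilyl)phenyl N-isopropylcarbamate, via N-silyl carbamate 3 (not isolated), via C-silylated N-silyl carbamate 4 (not isolated)
Conditions: TBSOTf, TMEDA, Et2O, 0 °C → rt; n-BuLi, TMEDA, −78 °C; TMSCl; aq. NaHSO4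
Reagents that add atoms: chlorotrimethylsilane, C[Si](C)(C)Cl
Why: Directed ortho-metalation: after transient N-silylation, n-BuLi should lithiate C2, the position flanked by the carbamate and a methoxy group (favoured over C4 between the two weaker methoxy directors), TMSCl traps the aryllithium and the N-silyl group is lost on acidic work-up.

Step 3
Reactants: 5 3,5-dimethoxy-2-(trimethylsilyl)phenyl N-isopropylcarbamate
Product: 7 3,5-dimethoxy-2-(trimethylsilyl)phenyl trifluoromethanesulfonate, via silyl phenol 6 (not isolated)
Conditions: Et2NH, DBU, MeCN, 40 °C; then PhNTf2, rt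
Reagents that add atoms: N-phenylbis(trifluoromethanesulfonimide), O=S(=O)(N(c1ccccc1)S(=O)(=O)C(F)(F)F)C(F)(F)F
Why: Base-induced E1cB cleavage of the N–H carbamate (the isocyanate is trapped by Et2NH as a urea) should free the phenoxide, which is O-sulfonylated in the same pot by PhNTf2 without loss of the aryl–silicon bond.

Step 4
Reactants: 8 (R)-malic acid
Product: 11 (3R)-3-hydroxy-4-methoxy-4-oxobutanoic acid, via trifluoroacetoxy anhydride 9 (not isolated), via O-trifluoroacetyl monoester 10 (not isolated)
Conditions: (CF3CO)2O, 0 °C → rt; evaporate; MeOH, rt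
Reagents that add atoms: methanol, CO
Why: Regioselective anhydride alcoholysis: the O-acylated cyclic anhydride should be opened by methanol at the more electrophilic carbonyl next to the acyloxy-bearing carbon, and methanol also strips the labile trifluoroacetate, all without touching the stereocentre.

Step 5
Reactants: 11 (3R)-3-hydroxy-4-methoxy-4-oxobutanoic acid
Product: 12 methyl (2R)-2-hydroxy-4-[methoxy(methyl)amino]-4-oxobutanoate
Conditions: MeNH(OMe)·HCl, EDC·HCl, HOBt, N-methylmorpholine, CH2Cl2, 0 °C → rt
Reagents that add atoms: N,O-dimethylhydroxylamine hydrochloride, CNOC.Cl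
Why: Carbodiimide-mediated amide coupling (Weinreb amide formation) should take place at the only free carboxylic acid, since the electron-poor α-hydroxy ester hydroxyl does not compete with the amine.

Step 6
Reactants: 12 methyl (2R)-2-hydroxy-4-[methoxy(methyl)amino]-4-oxobutanoate
Product: 13 methyl (2R)-5,5-dichloro-2-hydroxy-4-oxopentanoate
Conditions: CH2Cl2, LiN(iPr)2 (3.2 equiv), THF, −78 °C; AcOH, −78 °C
Reagents that add atoms: dichloromethane, ClCCl
Why: Carbenoid addition to a Weinreb amide: LiCHCl2 formed in situ should add to the amide rather than to the ester (deactivated by the neighbouring lithium alkoxide), and the chelated tetrahedral adduct survives until the cold acidic quench, so neither over-addition nor retro-aldol cleavage can occur.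

Step 7
Reactants: 13 methyl (2R)-5,5-dichloro-2-hydroxy-4-oxopentanoate
Product: 15 (3R,5S)-5-(dichloromethyl)-3-hydroxy-5-(prop-2-en-1-yl)oxolan-2-one, via diol ester 14 (not isolated)
Conditions: TiCl4, CH2Cl2, −78 °C; allylSiMe3; aq. NaHCO3; then TsOH (cat.), CH2Cl2, rt
Reagents that add atoms: allyltrimethylsilane, C=CC[Si](C)(C)C
Why: Hosomi–Sakurai allylation under chelation control: titanium binds the C2 alkoxide and the ketone oxygen in a six-membered chelate, the allylsilane should attack the ketone face anti to the ester-bearing carbon (new centre S, allyl cis to the 3-hydroxyl in the ring), and the tertiary alcohol then lactonises onto the methyl ester.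

Step 8
Reactants: 15 (3R,5S)-5-(dichloromethyl)-3-hydroxy-5-(prop-2-en-1-yl)oxolan-2-one
Product: 17 (3S,5S)-5-(dichloromethyl)-3-hydroxy-5-(prop-2-en-1-yl)oxolan-2-one, via inverted formate 16 (not isolated)
Conditions: HCO2H, PPh3, DIAD, THF, 0 °C → rt; then MeOH, TsOH (cat.), rt
Reagents that add atoms: formic acid, OC=O
Why: Mitsunobu inversion: formate should displace the activated C3 oxygen by SN2 from the opposite face, turning (3R) into (3S) so that the hydroxyl becomes cis to CHCl2, and the formate is removed by acid-catalysed transesterification, which never exposes a free tertiary alkoxide next to CHCl2.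

Step 9
Reactants: 17 (3S,5S)-5-(dichloromethyl)-3-hydroxy-5-(prop-2-en-1-yl)oxolan-2-one
Product: 18 (3S,5S)-3-(benzyloxy)-5-(dichloromethyl)-5-(prop-2-en-1-yl)oxolan-2-one
Conditions: BnOC(=NH)CCl3, TfOH (cat.), CH2Cl2/cyclohexane, 0 °C → rt
Reagents that add atoms: benzyl 2,2,2-trichloroacetimidate, N=C(OCc1ccccc1)C(Cl)(Cl)Cl
Why: Acid-catalysed O-benzylation with the trichloroacetimidate is the standard base-free way to benzylate α-hydroxy lactones and should proceed without epimerisation at C3 or ring opening.

Step 10
Reactants: 18 (3S,5S)-3-(benzyloxy)-5-(dichloromethyl)-5-(prop-2-en-1-yl)oxolan-2-one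
Product: 19 (3S,5R)-3-(benzyloxy)-5-(dichloromethyl)-5-(2-oxopropyl)oxolan-2-one
Conditions: PdCl2 (cat.), CuCl, O2 (1 atm), DMF/H2O, rt
Reagents that add atoms: water, O
Why: Tsuji–Wacker oxidation: Markovnikov hydroxypalladation of the terminal alkene should give the methyl ketone, while the lactone, the benzyl ether and the CHCl2 group are inert to these conditions.

Step 11
Reactants: 19 (3S,5R)-3-(benzyloxy)-5-(dichloromethyl)-5-(2-oxopropyl)oxolan-2-one
Product: 20 (3S,5R)-3-(benzyloxy)-5-(dichloromethyl)-5-(5,5,5-trifluoro-2,4-dioxopentyl)oxolan-2-one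
Conditions: LiN(SiMe3)2, THF, −78 °C; CF3CO2Et, −78 °C; 1 M HCl
Reagents that add atoms: ethyl trifluoroacetate, CCOC(=O)C(F)(F)F
Why: Crossed Claisen condensation: kinetic deprotonation at the unhindered methyl group (the other α-carbon is neopentyl-like) and C-trifluoroacetylation at −78 °C should give the 1,3-diketone, whose lithium hemiketal is stable until the acidic quench.

Step 12
Reactants: 7 3,5-dimethoxy-2-(trimethylsilyl)phenyl trifluoromethanesulfonate; 20 (3S,5R)-3-(benzyloxy)-5-(dichloromethyl)-5-(5,5,5-trifluoro-2,4-dioxopentyl)oxolan-2-one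
Product: 23 (3S,5R)-3-(benzyloxy)-5-(dichloromethyl)-5-[(6,8-dimethoxy-1-oxo-1H-isochromen-3-yl)methyl]oxolan-2-one, via 3,5-dimethoxybenzyne 21 (not isolated), via aryl trifluoromethyl ketone 22 (not isolated)
Conditions: CsF (3 equiv), MeCN, 80 °C
Reagents that add atoms: none
Why: Fluoride strips the silyl group and triflate departs to give benzyne 21; the diketonate of 20 should add through its central carbon at the aryne carbon remote from the methoxy group (future C4a), which leaves the aryl anion at C8a, stabilised inductively by the adjacent C8 methoxy group. That anion attacks the more electrophilic trifluoromethyl ketone (4-exo-trig), the strained benzocyclobutenoxide opens to aryl ketone 22 carrying a benzylic ketone enolate, and the enolate oxygen adds to the aryl trifluoromethyl ketone (6-exo-trig) before the hemiketal alkoxide expels CF3 as fluoroform, which closes ring B. The closest known reaction type is the acyl-alkylation of arynes by β-dicarbonyl compounds, including its use with trifluoromethyl β-diketones to deliver 3-substituted isocoumarins. No stereocentre is formed, and C3' and C5' of the lactone are spectators because the acidic diketone keeps the medium far from the basicity needed to enolise the lactone. The step needs regioselective addition to the unsymmetrical aryne (secured by the C8 methoxy group), C- rather than O-arylation (soft diketonate carbon) and migration of the trifluoroacetyl rather than the alkyl acyl group (higher electrophilicity of the CF3 ketone).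

Step 13
Reactants: 23 (3S,5R)-3-(benzyloxy)-5-(dichloromethyl)-5-[(6,8-dimethoxy-1-oxo-1H-isochromen-3-yl)methyl]oxolan-2-one
Product: 24 (3S,5R)-5-(dichloromethyl)-3-hydroxy-5-[(8-hydroxy-6-methoxy-1-oxo-1H-isochromen-3-yl)methyl]oxolan-2-one
Conditions: BCl3, C6HMe5, CH2Cl2, −78 → 0 °C; H2O
Reagents that add atoms: none
Why: Lewis-acid ether cleavage: BCl3 should remove the benzyl group (its cation is trapped by pentamethylbenzene) and, held between the C1 carbonyl and the peri C8 oxygen, cleave only the C8 methyl ether, leaving the C6 methyl ether, both lactone rings and the CHCl2 group intact.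

Compound list
1 | 3,5-dimethoxyphenol | COc1cc(O)cc(OC)c1 | starting material
2 | 3,5-dimethoxyphenyl N-isopropylcarbamate | COc1cc(OC)cc(OC(=O)NC(C)C)c1 | intermediate
3 | 3,5-dimethoxyphenyl N-(tert-butyldimethylsilyl)-N-isopropylcarbamate | COc1cc(OC)cc(OC(=O)N(C(C)C)[Si](C)(C)C(C)(C)C)c1 | intermediate (not isolated)
4 | 3,5-dimethoxy-2-(trimethylsilyl)phenyl N-(tert-butyldimethylsilyl)-N-isopropylcarbamate | COc1cc(OC)c([Si](C)(C)C)c(OC(=O)N(C(C)C)[Si](C)(C)C(C)(C)C)c1 | intermediate (not isolated)
5 | 3,5-dimethoxy-2-(trimethylsilyl)phenyl N-isopropylcarbamate | COc1cc(OC)c([Si](C)(C)C)c(OC(=O)NC(C)C)c1 | intermediate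
6 | 3,5-dimethoxy-2-(trimethylsilyl)phenol | COc1cc(OC)c([Si](C)(C)C)c(O)c1 | intermediate (not isolated)
7 | 3,5-dimethoxy-2-(trimethylsilyl)phenyl trifluoromethanesulfonate | COc1cc(OC)c([Si](C)(C)C)c(OS(=O)(=O)C(F)(F)F)c1 | intermediate
8 | (R)-malic acid, (2R)-2-hydroxybutanedioic acid | O=C(O)C[C@@H](O)C(=O)O | starting material
9 | (3R)-2,5-dioxooxolan-3-yl trifluoroacetate | O=C1C[C@@H](OC(=O)C(F)(F)F)C(=O)O1 | intermediate (not isolated)
10 | (3R)-4-methoxy-4-oxo-3-(trifluoroacetoxy)butanoic acid | O=C(O)C[C@@H](OC(=O)C(F)(F)F)C(=O)OC | intermediate (not isolated)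
11 | (3R)-3-hydroxy-4-methoxy-4-oxobutanoic acid | O=C(O)C[C@@H](O)C(=O)OC | intermediate
12 | methyl (2R)-2-hydroxy-4-[methoxy(methyl)amino]-4-oxobutanoate | CON(C)C(=O)C[C@@H](O)C(=O)OC | intermediate
13 | methyl (2R)-5,5-dichloro-2-hydroxy-4-oxopentanoate | ClC(Cl)C(=O)C[C@@H](O)C(=O)OC | intermediate
14 | methyl (2R,4S)-4-(dichloromethyl)-2,4-dihydroxyhept-6-enoate | C=CC[C@@](O)(C(Cl)Cl)C[C@@H](O)C(=O)OC | intermediate (not isolated)
15 | (3R,5S)-5-(dichloromethyl)-3-hydroxy-5-(prop-2-en-1-yl)oxolan-2-one | C=CC[C@@]1(C(Cl)Cl)C[C@@H](O)C(=O)O1 | intermediate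
16 | (3S,5S)-5-(dichloromethyl)-2-oxo-5-(prop-2-en-1-yl)oxolan-3-yl formate | C=CC[C@@]1(C(Cl)Cl)C[C@H](OC=O)C(=O)O1 | intermediate (not isolated)
17 | (3S,5S)-5-(dichloromethyl)-3-hydroxy-5-(prop-2-en-1-yl)oxolan-2-one | C=CC[C@@]1(C(Cl)Cl)C[C@H](O)C(=O)O1 | intermediate
18 | (3S,5S)-3-(benzyloxy)-5-(dichloromethyl)-5-(prop-2-en-1-yl)oxolan-2-one | C=CC[C@@]1(C(Cl)Cl)C[C@H](OCc2ccccc2)C(=O)O1 | intermediate
19 | (3S,5R)-3-(benzyloxy)-5-(dichloromethyl)-5-(2-oxopropyl)oxolan-2-one | CC(=O)C[C@@]1(C(Cl)Cl)C[C@H](OCc2ccccc2)C(=O)O1 | intermediate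
20 | (3S,5R)-3-(benzyloxy)-5-(dichloromethyl)-5-(5,5,5-trifluoro-2,4-dioxopentyl)oxolan-2-one | FC(F)(F)C(=O)CC(=O)C[C@@]1(C(Cl)Cl)C[C@H](OCc2ccccc2)C(=O)O1 | intermediate
21 | 3,5-dimethoxybenzyne (1,2-didehydro-3,5-dimethoxybenzene) | COC1=CC(OC)=CC#C1 | intermediate (not isolated)
22 | (3S,5R)-3-(benzyloxy)-5-(dichloromethyl)-5-{3-[3,5-dimethoxy-2-(trifluoroacetyl)phenyl]-2-oxopropyl}oxolan-2-one | COc1cc(OC)c(C(=O)C(F)(F)F)c(CC(=O)C[C@@]2(C(Cl)Cl)C[C@H](OCc3ccccc3)C(=O)O2)c1 | intermediate (not isolated)
23 | (3S,5R)-3-(benzyloxy)-5-(dichloromethyl)-5-[(6,8-dimethoxy-1-oxo-1H-isochromen-3-yl)methyl]oxolan-2-one | COc1cc(OC)c2c(=O)oc(C[C@@]3(C(Cl)Cl)C[C@H](OCc4ccccc4)C(=O)O3)cc2c1 | intermediate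
24 | (3S,5R)-5-(dichloromethyl)-3-hydroxy-5-[(8-hydroxy-6-methoxy-1-oxo-1H-isochromen-3-yl)methyl]oxolan-2-one | COc1cc(O)c2c(=O)oc(C[C@@]3(C(Cl)Cl)C[C@H](O)C(=O)O3)cc2c1 | target

Total step count: 13. Longest linear sequence: 10 steps (steps 4 to 13, from (R)-malic acid); the aryne precursor takes steps 1 to 3.

Steps most likely to fail

Step 12. The sequence may stall after acyl migration because the hemiketal alkoxide does not expel CF3. The aryne may also be lost to proton capture or O-arylation, and fluoride may trigger β-elimination across the CH2 next to C5', opening the lactone. The fallback sets out from 20 and returns at 23. The same diketone is C-arylated under CuI catalysis (Hurtley-type coupling; CuI, K3PO4, DMF, 90 °C) with 2-bromo-4,6-dimethoxybenzoic acid. The arylated diketone loses its trifluoroacetyl group by retro-Claisen cleavage to give 2-{3-[(2R,4S)-4-(benzyloxy)-2-(dichloromethyl)-5-oxooxolan-2-yl]-2-oxopropyl}-4,6-dimethoxybenzoic acid F1. Its carboxyl group then closes onto the ketone (cyclodehydration, completed with TsOH if needed) to give 23. This arylation, deacylation and lactonisation of 1,3-diketones with 2-halobenzoic acids is known chemistry.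

Step 7. Facial selectivity in the addition to the ketone may be poor, because the ester carbonyl competes for titanium and can loosen the chelate. The β-hydroxy ketone may also lose water under the Lewis acid. The fallback sets out from 17, carried as the mixture of C5 epimers, and returns at 19. The last two side-chain steps are reversed, so that the Tsuji–Wacker oxidation (PdCl2, CuCl, O2, DMF/H2O) is run on the free alcohol. The major epimer should give the open hydroxy ketone (3S,5R)-5-(dichloromethyl)-3-hydroxy-5-(2-oxopropyl)oxolan-2-one F2. The minor epimer has its new ketone cis to the 3-hydroxyl and should close to the bicyclic hemiketal (1S,5S)-5-(dichloromethyl)-3-hydroxy-3-methyl-2,6-dioxabicyclo[3.2.1]octan-7-one F3 (anomer mixture at C3). The two differ sharply in polarity and are separated. F2 is then benzylated with the trichloroacetimidate as in step 9 to give 19.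

Step 11. Proton transfer may move the enolate to the ring-side α-carbon, from which β-elimination of the lactone carboxylate opens the ring. The lactone α-hydrogen may also be removed, with loss of configuration at C3. The fallback sets out from 19 and returns at 20. Bu2BOTf and iPr2NEt (CH2Cl2, −78 °C) should form the boron enolate on the methyl side only, without equilibration. Aldol addition to trifluoroacetaldehyde, released from its ethyl hemiacetal, gives (3S,5R)-3-(benzyloxy)-5-(dichloromethyl)-5-(5,5,5-trifluoro-4-hydroxy-2-oxopentyl)oxolan-2-one F4 as both carbinol epimers. Dess–Martin periodinane then oxidises the carbinol to give 20.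

Further compounds
F1 | step 12 | 2-{3-[(2R,4S)-4-(benzyloxy)-2-(dichloromethyl)-5-oxooxolan-2-yl]-2-oxopropyl}-4,6-dimethoxybenzoic acid | COc1cc(OC)c(C(=O)O)c(CC(=O)C[C@@]2(C(Cl)Cl)C[C@H](OCc3ccccc3)C(=O)O2)c1
F2 | step 7 | (3S,5R)-5-(dichloromethyl)-3-hydroxy-5-(2-oxopropyl)oxolan-2-one | CC(=O)C[C@@]1(C(Cl)Cl)C[C@H](O)C(=O)O1
F3 | step 7 | (1S,5S)-5-(dichloromethyl)-3-hydroxy-3-methyl-2,6-dioxabicyclo[3.2.1]octan-7-one (anomer mixture at C3) | CC3(O)C[C@]1(C(Cl)Cl)C[C@H](O3)C(=O)O1
F4 | step 11 | (3S,5R)-3-(benzyloxy)-5-(dichloromethyl)-5-(5,5,5-trifluoro-4-hydroxy-2-oxopentyl)oxolan-2-one (both carbinol epimers) | OC(CC(=O)C[C@@]1(C(Cl)Cl)C[C@H](OCc2ccccc2)C(=O)O1)C(F)(F)F
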